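Count in minutes, since the clock you set is the run of 4.0 min, and what you are watching is whether the target outlives that clock.

| setting | south-east | north | east | north-east |
|---|---|---|---|---|
| substrate | 0.20 mM | 0.20 mM | 0.20 mM | 0.20 mM |
| partner | 0.240 mM | 0.240 mM | 0.240 mM | 0.240 mM |
| temperature | 50 °C |  | 20 °C | −10 °C |
| time | 4.0 min | 4.0 min | 4.0 min | 4.0 min |
| remark |  | at 50 °C until 80 s, from then on at −10 °C |  |  |

    substrate + partner → isomer of the product (k1 = 180 M⁻¹ s⁻¹, Ea1 = 43.0 kJ mol⁻¹)
    substrate + partner ⇌ target (K2 = 6800 M⁻¹, k2 = 79 M⁻¹ s⁻¹, Ea2 = 45.0 kJ mol⁻¹, ΔH2 = −69.0 kJ mol⁻¹)
    (constants at 20 °C)

- the list of constants is for 20 °C, to be carried to other temperatures by the activation energies and enthalpies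

* the best flask by amount of target, in percent of the substrate charged; "all alike" if 1.5 percentage points covers them all (south-east / north / east / north-east / all alike)
* amount of target at the end, in percent of the substrate charged, south-east
* amount of target at the end, in percent of the substrate charged, north
* amount of target at the end, in percent of the substrate charged, east
* amount of target at the end, in percent of the substrate charged, north-east

At any one moment the two forward steps split what reacts in the ratio of their constants, 2.28 towards the isomer of the product at 20 °C, so the target's opening share is 30.5% of what has reacted. With 43.0 kJ mol⁻¹ beside 45.0 kJ mol⁻¹, you can expect that split to drift little from flask to flask.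

What drifts is the way back, with constant k2/K2 and activation energy 114 kJ mol⁻¹, and target that falls back meets the same split, so 69.5% of it reappears as isomer of the product, which has no way back. I keep two times, the life of the target against falling back and the run.

At −10 °C that life is 297 min, so life over run is 74.2: this is the holding ratio, and well above one it means kinetic rather than thermodynamic control. At 20 °C the life is 86.1 s and the ratio 0.359, and at 50 °C the life is 1.12 s and the ratio 0.00467.

My own reckoning stops at an order: north-east should be best, east should be losing its target, and south-east should be drained. The north flask should lose what it made, since its hot stretch of 80 s is far longer than the hot life.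

The forecast goes further, naming north-east with 19.7%, then 5.8% in east, 0.08% in north and <0.001% in south-east, on the ground that “its reverse step has a high barrier”.

The run gives north-east as best, with 19.7%, against 5.72% in east, 0.0797% in north and 0% in south-east, so the forecast stands on each.

Watch the curve, which end figures hide: in the east flask, at holding ratio 0.359, target stands at 12.3% after 2.00 min and has fallen to 5.72% after 4.00 min. In the north-east flask, at ratio 74.2, target stands at 19.7% after 4.00 min and at 25.8% after 40.0 min, more than at the end of the run. In the south-east flask, at ratio 0.00467, the way back is the largest single effect: the same run without it ends at 32.1% of target instead of 0%.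

The constants used here are assumed; the rest is arithmetic.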